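1. Start from a one-step world: D goes to Z with a rate constant k proportional to L, and each L begins one chain. Test that on the runs below.

| setting | south-west | north-east | east | larch | maple |
|---|---|---|---|---|---|
| D | 0.80 M (fed, over 50 s) | 0.80 M (fed, over 50 s) | 0.80 M (fed, over 50 s) | 0.80 M (fed, over 50 s) | 0.80 M (fed, over 100 s) |
| L | 0.5 mol% | 2 mol% | 1 mol% | 1 mol% | 1 mol% |
| Q | 1.7 mM | 1.7 mM | 2.5 mM | 1.7 mM | 1.7 mM |
| remark | run made earlier; the fed solution adds 0.20 times the starting volume | run made earlier; the fed solution adds 0.20 times the starting volume | run made earlier; the fed solution adds 0.20 times the starting volume | the fed solution adds 0.20 times the starting volume | the fed solution adds 0.20 times the starting volume |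
| time |  |  |  | 40 min | 40 min |

- south-west (time / min: Z / %, D / %): 10.0: 11, 88; 20.0: 24, 75; 30.0: 32, 65; 40.0: 46, 55; 50.0: 52, 46
- north-east (time / min: Z / %, D / %): 4.00: 21, 74; 12.0: 64, 33; 20.0: 83, 17; 30.0: 91, 7; 50.0: 97, 3
- east (time / min: Z / %, D / %): 10.0: 30, 69; 20.0: 55, 50; 30.0: 65, 34; 40.0: 73, 25; 50.0: 81, 16

(standard deviation of a reading: 2 percentage points)

- every charge counts on the volume at the start, and the solution that is fed holds the whole dose
- the average divides the monomer in chains by the number of chains begun, living and dead together
- the numbers in the tables scatter with a standard deviation of 2 percentage points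
- the earlier runs do not show the number of chains; that part of a forecast is a guess

* which of the two ends with the longer chains by the average number of monomer units in a chain (chains begun, living or dead) ("neither" if they lie within 10%) (larch / maple / neither)
* average number of monomer units in a chain (chains begun, living or dead) at the end, larch
* average number of monomer units in a chain (chains begun, living or dead) at the end, maple

2. Read k as a first-order constant from one reading per run: 0.0155 min⁻¹ in the south-west run, 0.0924 min⁻¹ in the north-east run, 0.0367 min⁻¹ in the east run. From south-west to north-east, L grows by a factor 4.00 but k by 5.96, which is more. So doubt the one-step world.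

3. Write the balance of Q, the limiting reagent against L: in larch, 1.7 mM of Q meets 8.00 mM of L. Suppose each Q removes one L. Then define the free loading A, the charge of L minus the charge of Q on the starting volume: 6.30 mM in larch. The south-west run has 2.30 mM, the north-east run 14.3 mM, the east run 5.50 mM. The ratios of A to south-west are 6.22 and 2.39; those of k are 5.96 and 2.37.

4. Object: an order of 1.29 in L, with Q ignored, also fits. It gives larch a k of 0.0379 min⁻¹, while scaling by A gives 0.0407 min⁻¹. The two lie close, so keep A. The reacted share of D in larch is then 80.4%.

5. Object again: Q might end chains already begun. The length is then 80.4, not 102. The runs show no chain counts, so this stays a guess; commit to A.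

6. Check the feed. Maple's 1.7 min is far shorter than 24.6 min, the time 1/k. Reckon larch and maple as equal in length.

The forecast reads neither, with 100 for larch and 100 for maple, on the ground that “Q removes initiator or chains one-for-one”.

    G + Z → E (k = 0.0210 L mol⁻¹ min⁻¹)
    D + L → G + Z (k = 1.70 L mol⁻¹ min⁻¹)
    L + Q → J (k = 3800 L mol⁻¹ min⁻¹)
    D + G → Z + G, rate k4*[G]*[D] (k = 8.40 L mol⁻¹ min⁻¹)

Larch ends at 99.8 and maple at 99.4, so the answer is neither. In larch J stands at 0.00142 M in the whole volume, which is 1.70 mM on the starting volume, the charge of Q. Now take a neighbouring flask, maple with Q raised to 0.0068 M: A falls to 1.20 mM. Its Z at 40.0 min is 27.1%, and Z over A gives 181. The length stored for that neighbouring flask is 180.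

The data come from a simulation for substances that don't exist, and the scatter is random.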